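The γ-butyrolactone is assembled across its O1–C5 and C4–C3 bonds by a formal (3+2) annulation. The feature exploited is the O1–C5H2–C4H edge of the lactone ring, whose C4 stereocentre cannot be corrected by epimerisation: C5 and C4 are the alkene carbons of an enantiopure (Z)-alkenyl p-tolyl sulfoxide, and O1–C2–C3 comes from dichloroketene. O-Acylation of the sulfoxide, [3,3]-sigmatropic shift and thionium capture by the carboxylate form both bonds in one operation and relay sulfur chirality to C4. Chlorine and arylthio groups are then removed, and the pyranone arm is attached by trans-selective enolate alkylation with a 4-(bromomethyl)-2-pyranone ester.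

Key step: step 4

Lactone numbering used throughout: O1, C2 (C=O), C3 (α-carbon), C4 (β-carbon), C5 (OCH2).

Assumption: the sense of sulfur-to-carbon chirality transfer is taken from the chair-like transition-state model given in step 4, not from a recalled assignment. On that model the (R)-sulfoxide 7, made from (−)-menthyl (S)-p-toluenesulfinate, leads to the (R)-lactone 13.

Step 1
Reactants: 1 4-(bromomethyl)-1,2-dimethoxybenzene; 2 ethynylmagnesium bromide
Product: 3 1,2-dimethoxy-4-(prop-2-yn-1-yl)benzene
Conditions: 2 (3 equiv), CuCl (10 mol%), THF, 0 → 50 °C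
Reagents that add atoms: none
Why: Copper(I)-catalysed cross-coupling of a reactive benzylic bromide with an alkynyl Grignard reagent should give the skipped aryl alkyne, the excess of 2 keeping the product from being benzylated a second time; no stereocentre is formed.

Step 2
Reactants: 3 1,2-dimethoxy-4-(prop-2-yn-1-yl)benzene; 4 (1R,2S,5R)-menthyl (S)-p-toluenesulfinate
Product: 6 (S)-1,2-dimethoxy-4-[3-(p-tolylsulfinyl)prop-2-yn-1-yl]benzene, via alkynylmagnesium bromide 5 (not isolated)
Conditions: EtMgBr (1.0 equiv), THF, 0 °C → rt; then added to 4 in toluene, −20 °C; cold aqueous quench (NH4Cl buffer)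
Reagents that add atoms: none
Why: Andersen sulfoxide synthesis, in which the alkynyl Grignard 5 displaces menthoxide from sulfur of 4 with inversion and so sets the sulfur stereocentre, while toluene and low temperature should restrain base-induced propargyl-to-allenyl isomerisation of the doubly activated CH2.

Step 3
Reactants: 6 (S)-1,2-dimethoxy-4-[3-(p-tolylsulfinyl)prop-2-yn-1-yl]benzene
Product: 7 (R,Z)-1,2-dimethoxy-4-[3-(p-tolylsulfinyl)prop-2-en-1-yl]benzene
Conditions: H2 (1 atm), RhCl(PPh3)3 (5 mol%), toluene, rt
Reagents that add atoms: none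
Why: Homogeneous syn-hydrogenation with Wilkinson's catalyst should stop at the (Z)-alkene because the sulfinyl-substituted alkene is a poor substrate for further reduction; the geometry follows from syn delivery of H2 and the sulfur stereocentre is untouched (its descriptor changes to R only because p-tolyl outranks alkenyl).

Step 4
Reactants: 7 (R,Z)-1,2-dimethoxy-4-[3-(p-tolylsulfinyl)prop-2-en-1-yl]benzene; 8 trichloroacetyl chloride
Product: 12 (4S,5R)-3,3-dichloro-4-(3,4-dimethoxybenzyl)-5-(p-tolylthio)dihydrofuran-2(3H)-one, via dichloroketene 9 (not isolated), via acyloxysulfonium enolate 10 (not isolated), via thionium carboxylate 11 (not isolated)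
Conditions: Zn–Cu couple (4 equiv), 8 (2.5 equiv, slow addition), THF, −45 → 0 °C
Reagents that add atoms: none
Why: Zinc dechlorinates 8 to dichloroketene 9, whose carbonyl carbon is attacked by the sulfinyl oxygen of 7 to give acyloxysulfonium enolate 10; a [3,3]-sigmatropic shift (S–O broken, enolate carbon bonded to the alkene β-carbon) gives thionium carboxylate 11, and a carboxylate oxygen closes onto the thionium carbon to give 12. This is the known vinyl sulfoxide–dichloroketene lactonisation, an additive Pummerer annulation that is formally a (3+2) process. The lactone ring closes by 5-exo-trig attack of carboxylate oxygen on the C=S+ carbon. C4 is set by chirality transfer from sulfur through a chair-like six-membered transition state in which S–O lies perpendicular to the alkene plane, the tolyl group is pseudo-equatorial and the sulfur lone pair points toward the Z substituent (A1,3 strain); C5 follows from the Z geometry, because ring closure should be faster than C4–C5 rotation, which gives the 4,5-cis lactone, and C5 is erased in step 5. The step needs the sigmatropic shift to outrun γ-deprotonation at the benzylic CH2 (vinylogous Pummerer pathway) and ketene–alkene [2+2] addition; the shift is intramolecular within the tethered enolate, the sulfinyl alkene is electron-poor, and the temperature is low.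

Step 5
Reactants: 12 (4S,5R)-3,3-dichloro-4-(3,4-dimethoxybenzyl)-5-(p-tolylthio)dihydrofuran-2(3H)-one
Product: 13 (R)-4-(3,4-dimethoxybenzyl)dihydrofuran-2(3H)-one
Conditions: Bu3SnH (3.5 equiv), AIBN (0.2 equiv, portionwise), toluene, 100 °C
Reagents that add atoms: none
Why: Radical chain reduction with tributyltin hydride, in which stannyl radicals abstract both α-chlorines and cleave the C–S bond of the O,S-acetal and each carbon radical is quenched by Sn–H, so that C5 becomes CH2 while C4, which never becomes a radical centre, keeps its configuration.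

Step 6
Reactants: 14 ethyl 3-methylbut-2-enoate; 15 diethyl oxalate
Product: 17 4-methyl-2-oxo-2H-pyran-6-carboxylic acid, via potassium dienolate 16 (not isolated)
Conditions: KOEt (1.05 equiv), Et2O–EtOH, 0 °C → rt; then conc. HCl, 100 °C
Reagents that add atoms: water, O
Why: Vinylogous Claisen condensation at the γ-methyl of 14 with oxalate gives dienolate 16, and in hot hydrochloric acid the enol oxygen lactonises onto the distal ester (6-exo-trig) and the remaining ester is hydrolysed, the classical entry to 2-pyranone-6-carboxylic acids; no stereocentre is involved.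

Step 7
Reactants: 17 4-methyl-2-oxo-2H-pyran-6-carboxylic acid
Product: 18 tert-butyl 4-methyl-2-oxo-2H-pyran-6-carboxylate
Conditions: tert-butyl 2,2,2-trichloroacetimidate (2 equiv), BF3·OEt2 (cat.), CH2Cl2–THF, rt
Reagents that add atoms: tert-butyl 2,2,2-trichloroacetimidate, CC(C)(C)OC(=N)C(Cl)(Cl)Cl
Why: Acid-catalysed tert-butylation of the carboxylic acid with the trichloroacetimidate proceeds by tert-butyl cation transfer under base-free conditions that should leave the base-sensitive 2-pyranone intact.

Step 8
Reactants: 18 tert-butyl 4-methyl-2-oxo-2H-pyran-6-carboxylate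
Product: 19 tert-butyl 4-(bromomethyl)-2-oxo-2H-pyran-6-carboxylate
Conditions: NBS (1.05 equiv), AIBN (5 mol%), PhCF3, 85 °C
Reagents that add atoms: N-bromosuccinimide, O=C1CCC(=O)N1Br
Why: Wohl–Ziegler bromination, in which hydrogen abstraction from the 4-methyl group (the γ-position of the unsaturated lactone) gives a delocalised radical, so bromine should enter the side chain and not the electron-poor ring.

Step 9
Reactants: 13 (R)-4-(3,4-dimethoxybenzyl)dihydrofuran-2(3H)-one; 19 tert-butyl 4-(bromomethyl)-2-oxo-2H-pyran-6-carboxylate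
Product: 21 tert-butyl 4-{[(3R,4R)-4-(3,4-dimethoxybenzyl)-2-oxotetrahydrofuran-3-yl]methyl}-2-oxo-2H-pyran-6-carboxylate, via lithium enolate 20 (not isolated)
Conditions: LiHMDS (1.05 equiv), THF, −78 °C; then 19 (1.1 equiv), −78 → −40 °C; AcOH quench at −78 °C
Reagents that add atoms: none
Why: Alkylation of lithium enolate 20 with the SN2-reactive allylic-type bromide 19 should occur on the face opposite the C4 benzyl group, which sets C3 as (R) and gives the trans-3,4-disubstituted lactone (the usual diastereocontrol in enolate alkylation of β-substituted γ-butyrolactones).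

Step 10
Reactants: 21 tert-butyl 4-{[(3R,4R)-4-(3,4-dimethoxybenzyl)-2-oxotetrahydrofuran-3-yl]methyl}-2-oxo-2H-pyran-6-carboxylate
Product: 22 4-{[(3R,4R)-4-(3,4-dimethoxybenzyl)-2-oxotetrahydrofuran-3-yl]methyl}-2-oxo-2H-pyran-6-carboxylic acid
Conditions: TFA–CH2Cl2 (1:3), 0 °C → rt
Reagents that add atoms: none
Why: Acidolysis of the tert-butyl ester (AAL1 cleavage with loss of isobutylene) should free the carboxylic acid under conditions in which the lactone, the 2-pyranone, the aryl methyl ethers and the C3 stereocentre are stable.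

Compound list
1 | 4-(bromomethyl)-1,2-dimethoxybenzene (3,4-dimethoxybenzyl bromide) | COc1ccc(CBr)cc1OC | starting material
2 | ethynylmagnesium bromide | C#C[Mg]Br | starting material
3 | 1,2-dimethoxy-4-(prop-2-yn-1-yl)benzene | COc1ccc(CC#C)cc1OC | intermediate
4 | (1R,2S,5R)-menthyl (S)-p-toluenesulfinate | C[C@@H]1CC[C@H]([C@@H](C1)O[S@](=O)c1ccc(C)cc1)C(C)C | starting material
5 | [3-(3,4-dimethoxyphenyl)prop-1-yn-1-yl]magnesium bromide | COc1ccc(CC#C[Mg]Br)cc1OC | intermediate
6 | (S)-1,2-dimethoxy-4-[3-(p-tolylsulfinyl)prop-2-yn-1-yl]benzene | COc1ccc(CC#C[S@@](=O)c2ccc(C)cc2)cc1OC | intermediate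
7 | (R,Z)-1,2-dimethoxy-4-[3-(p-tolylsulfinyl)prop-2-en-1-yl]benzene | COc1ccc(C/C=C\[S@@](=O)c2ccc(C)cc2)cc1OC | intermediate
8 | trichloroacetyl chloride | ClC(=O)C(Cl)(Cl)Cl | starting material
9 | dichloroketene | ClC(Cl)=C=O | intermediate
10 | acyloxysulfonium enolate zwitterion from 7 and 9 (sulfur configuration as in 7, Z-alkene) | COc1ccc(C/C=C\[S@@+](OC([O-])=C(Cl)Cl)c2ccc(C)cc2)cc1OC | intermediate
11 | thionium carboxylate zwitterion, 2,2-dichloro-3-(3,4-dimethoxybenzyl)-4-(p-tolylsulfonio)but-3-enoate with C3 configured as C4 of 12 | COc1ccc(C[C@@H](C=[S+]c2ccc(C)cc2)C(Cl)(Cl)C(=O)[O-])cc1OC | intermediate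
12 | (4S,5R)-3,3-dichloro-4-(3,4-dimethoxybenzyl)-5-(p-tolylthio)dihydrofuran-2(3H)-one (4,5-cis) | COc1ccc(C[C@H]2[C@@H](Sc3ccc(C)cc3)OC(=O)C2(Cl)Cl)cc1OC | intermediate
13 | (R)-4-(3,4-dimethoxybenzyl)dihydrofuran-2(3H)-one | COc1ccc(C[C@H]2COC(=O)C2)cc1OC | intermediate
14 | ethyl 3-methylbut-2-enoate | CCOC(=O)C=C(C)C | starting material
15 | diethyl oxalate | CCOC(=O)C(=O)OCC | starting material
16 | potassium 1,6-diethoxy-4-methyl-1,6-dioxohexa-2,4-dien-2-olate (alkene geometry not fixed) | CCOC(=O)C([O-])=CC(C)=CC(=O)OCC.[K+] | intermediate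
17 | 4-methyl-2-oxo-2H-pyran-6-carboxylic acid | Cc1cc(C(=O)O)oc(=O)c1 | intermediate
18 | tert-butyl 4-methyl-2-oxo-2H-pyran-6-carboxylate | Cc1cc(C(=O)OC(C)(C)C)oc(=O)c1 | intermediate
19 | tert-butyl 4-(bromomethyl)-2-oxo-2H-pyran-6-carboxylate | BrCc1cc(C(=O)OC(C)(C)C)oc(=O)c1 | intermediate
20 | lithium enolate of 13 | COc1ccc(C[C@H]2COC(O[Li])=C2)cc1OC | intermediate
21 | tert-butyl 4-{[(3R,4R)-4-(3,4-dimethoxybenzyl)-2-oxotetrahydrofuran-3-yl]methyl}-2-oxo-2H-pyran-6-carboxylate | COc1ccc(C[C@H]2COC(=O)[C@@H]2Cc2cc(C(=O)OC(C)(C)C)oc(=O)c2)cc1OC | intermediate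
22 | 4-{[(3R,4R)-4-(3,4-dimethoxybenzyl)-2-oxotetrahydrofuran-3-yl]methyl}-2-oxo-2H-pyran-6-carboxylic acid | COc1ccc(C[C@H]2COC(=O)[C@@H]2Cc2cc(C(=O)O)oc(=O)c2)cc1OC | target

Total step count: 10. Longest linear sequence: 7 steps (steps 1, 2, 3, 4, 5, 9, 10); the pyranone branch (steps 6, 7, 8) joins at step 9.

Steps most likely to fail

Step 4. The acyloxysulfonium enolate may lose a benzylic γ-proton (vinylogous Pummerer pathway) faster than it rearranges, or the shift may pass in part through the arrangement with the tolyl group inside, which would erode the configurational purity at C4. The fallback sets out from 1 and returns at 13; it gives up the one-step formation of both ring bonds and sets C4 by auxiliary control. The sodium enolate of commercial (R)-4-benzyl-3-(pent-4-enoyl)oxazolidin-2-one (C=CCCC(=O)N1[C@H](Cc2ccccc2)COC1=O; NaHMDS, THF, −78 °C) would be alkylated with 1 in an Evans alkylation, the electrophile entering anti to the auxiliary benzyl group, to give (R)-4-benzyl-3-[(S)-2-(3,4-dimethoxybenzyl)pent-4-enoyl]oxazolidin-2-one F1. LiBH4 (Et2O, 1 equiv H2O, 0 °C) would cleave the auxiliary and give (S)-2-(3,4-dimethoxybenzyl)pent-4-en-1-ol F2. Lemieux–Johnson cleavage of the terminal alkene (OsO4 cat., NaIO4, 2,6-lutidine, dioxane–H2O) would deliver, after spontaneous ring closure, (4R)-4-(3,4-dimethoxybenzyl)tetrahydrofuran-2-ol F3. Oxidation of the lactol (TEMPO cat., PhI(OAc)2, CH2Cl2) would then give 13.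

Step 8. Electrophilic bromination of the pyranone ring at C3 or C5, or a second bromination of the methyl group, may compete with the radical chain. The fallback sets out from 18 and returns at 19 and raises the methyl group to the alcohol level by non-radical chemistry. Selenium dioxide oxidation (SeO2, dioxane, 100 °C) should give tert-butyl 4-formyl-2-oxo-2H-pyran-6-carboxylate F4. Luche reduction (NaBH4, CeCl3·7H2O, MeOH, −40 °C) should give tert-butyl 4-(hydroxymethyl)-2-oxo-2H-pyran-6-carboxylate F5. An Appel reaction (CBr4, PPh3, CH2Cl2, 0 °C) would then give 19.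

Step 9. The strongly basic lactone enolate may deprotonate the acidic CH2Br group of 19 or add to the pyranone ring (1,6-addition, ring opening) instead of displacing bromide. The fallback sets out from 13 and returns at 22 and replaces the hard enolate by a soft, carbonate-generated one. C-Acylation of 13 (LiHMDS 2.1 equiv, THF, −78 °C; then Boc2O) should give tert-butyl (4R)-4-(3,4-dimethoxybenzyl)-2-oxotetrahydrofuran-3-carboxylate F6 (C3 epimers). Alkylation of F6 with 19 (K2CO3, acetone, rt), anti to the C4 benzyl group, should give tert-butyl (4R)-3-{[6-(tert-butoxycarbonyl)-2-oxo-2H-pyran-4-yl]methyl}-4-(3,4-dimethoxybenzyl)-2-oxotetrahydrofuran-3-carboxylate F7 (pyranylmethyl trans to the 4-benzyl group). TFA–CH2Cl2 would remove both tert-butyl esters to give (4R)-3-[(6-carboxy-2-oxo-2H-pyran-4-yl)methyl]-4-(3,4-dimethoxybenzyl)-2-oxotetrahydrofuran-3-carboxylic acid F8. Heating (toluene–AcOH, 100 °C) should decarboxylate the malonic-type acid and let the α-centre settle through the enol in the thermodynamically preferred trans arrangement, giving 22.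

Further compounds
F1 | step 4 | (R)-4-benzyl-3-[(S)-2-(3,4-dimethoxybenzyl)pent-4-enoyl]oxazolidin-2-one | C=CC[C@@H](Cc1ccc(OC)c(OC)c1)C(=O)N1[C@H](Cc2ccccc2)COC1=O
F2 | step 4 | (S)-2-(3,4-dimethoxybenzyl)pent-4-en-1-ol | C=CC[C@@H](Cc1ccc(OC)c(OC)c1)CO
F3 | step 4 | (4R)-4-(3,4-dimethoxybenzyl)tetrahydrofuran-2-ol (anomer mixture) | COc1ccc(C[C@H]2COC(O)C2)cc1OC
F4 | step 8 | tert-butyl 4-formyl-2-oxo-2H-pyran-6-carboxylate | O=Cc1cc(C(=O)OC(C)(C)C)oc(=O)c1
F5 | step 8 | tert-butyl 4-(hydroxymethyl)-2-oxo-2H-pyran-6-carboxylate | OCc1cc(C(=O)OC(C)(C)C)oc(=O)c1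
F6 | step 9 | tert-butyl (4R)-4-(3,4-dimethoxybenzyl)-2-oxotetrahydrofuran-3-carboxylate (C3 epimers) | COc1ccc(C[C@H]2COC(=O)C2C(=O)OC(C)(C)C)cc1OC
F7 | step 9 | tert-butyl (4R)-3-{[6-(tert-butoxycarbonyl)-2-oxo-2H-pyran-4-yl]methyl}-4-(3,4-dimethoxybenzyl)-2-oxotetrahydrofuran-3-carboxylate (pyranylmethyl trans to the 4-benzyl group) | COc1ccc(C[C@H]2COC(=O)[C@@]2(Cc2cc(C(=O)OC(C)(C)C)oc(=O)c2)C(=O)OC(C)(C)C)cc1OC
F8 | step 9 | (4R)-3-[(6-carboxy-2-oxo-2H-pyran-4-yl)methyl]-4-(3,4-dimethoxybenzyl)-2-oxotetrahydrofuran-3-carboxylic acid (pyranylmethyl trans to the 4-benzyl group) | COc1ccc(C[C@H]2COC(=O)[C@@]2(Cc2cc(C(=O)O)oc(=O)c2)C(=O)O)cc1OC
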